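## The problem

Compound 28 is a cyclopentane (ring carbons C1–C5) with four contiguous stereocentres, all mutually trans: a 1,3-dihydroxypropan-2-yl group on C5, an acyloxymethyl group (C6) on C1, a methyl on C2 and an acyloxy group on C3; C4 is a methylene. Both acyl groups are the same (3S,4E)-4-formyl-3-(2-oxoethyl)hex-4-enoyl unit. Each carries a stereocentre (C3′) too far from the ring to be controlled by it, an (E)-2-ethylidene enal and an enolisable aliphatic aldehyde. These 1,5-dialdehyde arms will not survive base (aldol condensation, E/Z equilibration, acyl migration to the free diol), hydride, organometallic reagents or oxidants, so they must arrive last, masked, and be released under mild acid. The hydroxyls to be acylated (secondary O3, primary O6) must be distinguished from the two primary hydroxyls of the C5 diol, so the diol has to be capped while O3 and O6 are free. In the ring, C5 has no neighbour to direct it and is best set by a catalyst; C1 can then be set trans to C5 by alkylation of a cyclic enolate, and C2 and C3 can be set from C1 and C5 if the ring is closed between C2 and C3. The structure invites that closure: the oxygen on C3 and the methyl on C2 are vicinal and trans, the pattern left by a reductive ketyl–olefin cyclisation in which a C3 aldehyde adds to the inner carbon of a vinyl group on C1 and the alkene terminus becomes the C2 methyl.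

## Retrosynthesis

**Unmasking and ester bonds.** Target 28 is traced to its fully masked form 27 (four dimethyl acetals, diol as acetonide), so one aqueous-acid step ends the synthesis. Cutting the two ester C–O bonds of 27 gives core diol 16 and two equivalents of acid 26. This is preferred to building the side chains on the core because it halves the molecule and lets the remote C3′ centre be made once, on a small compound whose purity can be checked. The esterification must acylate a primary and a hindered secondary alcohol without touching acetals; the stereocentre of 26 is β to the carboxyl, so activation cannot epimerise it.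

**Diol on C5 and protecting-group order.** No skeletal bond is cut between 16 and cyclopentanol 11. The 1,3-diol is traced through acetonide 15, triol 14 and alkylborane 13 to allylic alcohol 12, and from there to the silyl ether 11. A 3-silyloxyprop-1-en-2-yl group is chosen as the latent diol because it can be introduced as an alkenyl nucleophile and is a spectator in the ring closure. Benzyl on O6 and silyl on the allylic oxygen are orthogonal, so the sequence desilylation, hydroboration, acetonide, hydrogenolysis leaves exactly O3–H and O6–H free in 16.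

**C2–C3 bond (key step).** Cyclopentanol 11 is opened between C2 and C3 to hex-5-enal 10. Cuts at C1–C5 or C3–C4 would each remove one stereocentre and leave the trans O/CH3 pair to be made separately. The C2–C3 cut removes two stereocentres, the ring and the methyl group together, and leaves an acyclic precursor with only two adjacent stereocentres. The forward reaction must give 5-exo closure onto the vinyl group only, and hydroxyl trans to methyl.

**Hexenal as an opened lactone.** Aldehyde 10 comes from alcohol 9, which is the methylenation product (ylide from 8) of lactol 7, itself the reduction product of lactone 6. The C=C bond of the vinyl group is the bond cut. The two stereocentres of 10 thus become the 3,4-trans centres of a six-membered lactone, where relative configuration is easy to control; the lactone oxygen ends as the C3 hydroxyl oxygen.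

**C1–C6 bond.** Lactone 6 is cut at the exocyclic bond on the α-carbon to lactone 4 and benzyl chloromethyl ether 5. Enolate alkylation anti to the C4 substituent sets C1 from C5 and brings O6 already protected. An aldol with formaldehyde would need a separate protection step.

**C5–alkenyl bond.** Lactone 4 is cut between the ring carbon and the alkenyl group to 5,6-dihydro-2H-pyran-2-one 3 and alkenylboronate 2, which comes from silyl propargyl ether 1 by α-selective borylation. This places the one stereocentre that nothing else can direct under catalyst control, at the first C–C bond-forming step.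

**Side chain, C2′–C3′ bond.** Acid 26 comes from ester 25 and malonate 24. Malonate 24 is cut at the bond between the malonate carbon and C3′, giving dienal 21 and dimethyl malonate 22 by way of aldehyde 23. The iminium-catalysed Michael addition gives the aldehyde arm at the correct oxidation level and sets C3′ by catalyst control.

**Side chain, C3′–C4′ bond and alkene geometry.** Dienal 21 is cut between the two alkene units to iodo acetal 19 and acrolein 20. Acetal 19 comes from iodoenal 18 and crotonaldehyde 17. The Z-iodide fixes the E-geometry of the future enal before any stereocentre exists.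

## Roads not taken

**Alternative 1:** The C2′–C3′ bonds are cut with the side chains already on the core. Diol 16 would be converted into its bis(allyl malonate) A2, and the iminium catalyst of step 15 would add both malonate arms to two molecules of dienal 21, giving bis-adduct A1.
- Merits: acid 26 is never isolated, the Krapcho and saponification steps disappear, and the core is acylated with a small unhindered reagent.
- Weak points: two enantioselective additions must succeed on one late intermediate, so catalyst imperfection appears as diastereomers of a valuable compound. A1 also carries two free aldehydes and two allylic acetals through a Pd(PPh3)4-mediated deallylative decarboxylation, and the malonate on hindered O3 may react more slowly than 22.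
- Comparison: step count is about equal and Alternative 1 is more convergent late. The chosen plan runs the same Michael addition once, on 21 and 22, where the purity of 26 can be checked and raised before it is committed. Alternative 1 also needs the same core 16, so it competes only with steps 15–18, not with the ring construction.

**Alternative 2:** The C2–CH3 and C1–C6 bonds are cut, leading back to (R)-4-(tert-butyldimethylsilyloxy)cyclopent-2-en-1-one A4. Lithium dimethylcuprate A5 would add its methyl group anti to the silyloxy group, and the resulting enolate would be trapped at C1 by monomeric formaldehyde A6 to give all-trans ketone A3.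
- Merit, and here it is clearly better: three of the four ring stereocentres, with correct relative and absolute configuration, come in one step from a commercial enantiopure enone. The chosen plan needs seven steps before its ring exists.
- Weak points: the ketone carbon of A3 is C5 of the target and must become a CH bearing the dihydroxypropyl branch trans to C1. That requires olefination or condensation on a ketone flanked by an epimerisable centre with a β-hydroxymethyl group (retro-aldol, dehydration) and by a β-silyloxy group that eliminates once the ketone enolises towards C4. The resulting alkene must then be reduced with a facial selectivity that nothing in the molecule secures. Trapping cuprate enolates with formaldehyde is also capricious.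
- Comparison: against the brevity of Alternative 2, the chosen plan fixes C5 first, by a catalyst, with its three-carbon branch in place, and never passes through a β-oxygenated ketone.

**Alternative 3:** The ring is cut at C1–C2 and C3–C4 into ethyl buta-2,3-dienoate A8 and (E)-pent-3-en-2-one A9. A chiral phosphine adds to A8 and the zwitterion joins its α-carbon to the enone β-carbon and its γ-carbon to the enone α-carbon, giving cyclopentene A7. Later the acetyl group would become the C3 oxygen by Baeyer–Villiger oxidation, the ester the C6 hydroxymethyl, and the C5 branch would come from a malonate conjugate addition, with C1 and C5 settling trans by equilibration from the C2 methyl centre.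
- Merits: the cheapest starting materials, a catalytic step forming two C–C bonds and two stereocentres at once, and no early protecting groups; up to the ring it is the shorter route.
- Weak points: the regioisomeric annulation mode competes for simple β-alkyl enones, and enantio- and cis/trans control with an acyclic aliphatic enone are modest. A cyclopentene-1-carboxylate is a poor Michael acceptor, three centres (C1, C3, C5) would rest on equilibration, and the oxidation-level changes (ketone to ester oxygen, ester to alcohol, malonate to diol) add steps that cancel the early gain.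
- Comparison: in the chosen plan each ring centre is set by a defined kinetic element, and the C3 oxygen and C2 methyl are produced in final form by the ring closure itself.

Key step: step 7

Remark on the chemistry: the sense of induction in steps 2 and 15 is assigned from the accepted models for these catalyst classes; if either proved opposite, the antipodal ligand or catalyst would be used with no other change. Compound 28 is treated as the open tetra-aldehyde; hemiacetals with its free diol are reversible forms of the same compound.

## Route

Step 1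
Reactants: 1 tert-butyldimethyl(prop-2-yn-1-yloxy)silane
Product: 2 2-[3-(tert-butyldimethylsilyloxy)prop-1-en-2-yl]-4,4,5,5-tetramethyl-1,3,2-dioxaborolane
Conditions: B2pin2, (SIMes)CuCl (5 mol%; SIMes = 1,3-dimesitylimidazolin-2-ylidene), NaOt-Bu (5 mol%), MeOH, THF, −50 → −15 °C
Reagents that add atoms: bis(pinacolato)diboron, CC1(C)OB(OC1(C)C)B1OC(C)(C)C(C)(C)O1
Why: Copper-catalysed protoboration of a terminal alkyne; with an N-aryl carbene ligand and a propargylic ether the Cu–B bond adds with boron on the internal carbon, and methanol protonates the alkenylcopper, giving the 1,1-disubstituted alkenylboronate. No stereocentre is formed.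

Step 2
Reactants: 2 2-[3-(tert-butyldimethylsilyloxy)prop-1-en-2-yl]-4,4,5,5-tetramethyl-1,3,2-dioxaborolane; 3 5,6-dihydro-2H-pyran-2-one
Product: 4 (R)-4-[3-(tert-butyldimethylsilyloxy)prop-1-en-2-yl]tetrahydro-2H-pyran-2-one
Conditions: [RhCl(C2H4)2]2 (2.5 mol%), (R)-BINAP (6 mol%), aq. KOH (10 mol%), dioxane/H2O 10:1, 50 °C
Reagents that add atoms: none
Why: Hayashi–Miyaura conjugate addition: the alkenyl group is transferred from boron to monovalent rhodium, inserts into the lactone C=C and the rhodium enolate is hydrolysed. The BINAP ligand selects the enone face, and (R)-BINAP is expected to give the R centre (C5 of the target) by analogy with cyclic enones.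

Step 3
Reactants: 4 (R)-4-[3-(tert-butyldimethylsilyloxy)prop-1-en-2-yl]tetrahydro-2H-pyran-2-one; 5 benzyl chloromethyl ether
Product: 6 (3R,4R)-3-[(benzyloxy)methyl]-4-[3-(tert-butyldimethylsilyloxy)prop-1-en-2-yl]tetrahydro-2H-pyran-2-one
Conditions: LiN(i-Pr)2, THF, −78 °C; then 5, DMPU, −78 → −40 °C
Reagents that add atoms: none
Why: Alkylation of the lithium lactone enolate with a reactive alkoxymethyl chloride. The electrophile approaches anti to the C4 alkenyl group, so the new centre (C1 of the target) is set trans to C5 by substrate control.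

Step 4
Reactants: 6 (3R,4R)-3-[(benzyloxy)methyl]-4-[3-(tert-butyldimethylsilyloxy)prop-1-en-2-yl]tetrahydro-2H-pyran-2-one
Product: 7 (3R,4R)-3-[(benzyloxy)methyl]-4-[3-(tert-butyldimethylsilyloxy)prop-1-en-2-yl]tetrahydro-2H-pyran-2-ol (anomer mixture)
Conditions: i-Bu2AlH, CH2Cl2, −78 °C; aq. potassium sodium tartrate
Reagents that add atoms: none
Why: Partial reduction of a lactone to the lactol; the tetrahedral aluminium hemiacetal is stable at −78 °C and collapses only on work-up. The anomeric centre is of no consequence.

Step 5
Reactants: 7 (3R,4R)-3-[(benzyloxy)methyl]-4-[3-(tert-butyldimethylsilyloxy)prop-1-en-2-yl]tetrahydro-2H-pyran-2-ol; 8 methyltriphenylphosphonium bromide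
Product: 9 (3R,4R)-4-[(benzyloxy)methyl]-3-[3-(tert-butyldimethylsilyloxy)prop-1-en-2-yl]hex-5-en-1-ol
Conditions: 8, KOt-Bu, THF, 0 °C; then 7, 0 °C → rt
Reagents that add atoms: none
Why: Wittig methylenation of the hydroxy-aldehyde tautomer of the lactol; excess ylide deprotonates the lactol and drives ring opening. It gives the vinyl group whose terminus becomes the C2 methyl and frees the primary alcohol; low temperature keeps the α-centre intact.

Step 6
Reactants: 9 (3R,4R)-4-[(benzyloxy)methyl]-3-[3-(tert-butyldimethylsilyloxy)prop-1-en-2-yl]hex-5-en-1-ol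
Product: 10 (3R,4R)-4-[(benzyloxy)methyl]-3-[3-(tert-butyldimethylsilyloxy)prop-1-en-2-yl]hex-5-enal
Conditions: Dess–Martin periodinane, CH2Cl2, 0 °C → rt
Reagents that add atoms: none
Why: Dess–Martin oxidation of a primary alcohol to the aldehyde under near-neutral conditions. The aldehyde has no α-stereocentre, and the silyl ether, benzyl ether and both alkenes are inert.

Step 7
Reactants: 10 (3R,4R)-4-[(benzyloxy)methyl]-3-[3-(tert-butyldimethylsilyloxy)prop-1-en-2-yl]hex-5-enal
Product: 11 (1R,2R,3S,4R)-3-[(benzyloxy)methyl]-4-[3-(tert-butyldimethylsilyloxy)prop-1-en-2-yl]-2-methylcyclopentan-1-ol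
Conditions: SmI2 (2.5 equiv), HMPA (10 equiv), t-BuOH (2 equiv), THF, 0 °C; slow addition of 10 (syringe pump)
Reagents that add atoms: none
Why: Divalent samarium (SmI2 activated by HMPA) transfers one electron to the aldehyde, and the samarium-bound ketyl radical adds to the inner carbon of the vinyl group in a 5-exo-trig closure that forms the C2–C3 bond and the cyclopentane; the primary radical is reduced by a second SmI2 to an alkylsamarium that t-BuOH protonates, so the alkene terminus ends as the C2 methyl. The closest known reaction type is the SmI2–HMPA ketyl–olefin cyclisation of δ,ε-unsaturated carbonyl compounds onto unactivated alkenes. The carbinol centre (C3) is set by the bulky HMPA-solvated O–Sm group pointing away from the alkene in the chair-like transition state, which places hydroxyl trans to the developing methyl. The methyl-bearing centre (C2) is set by the existing centres: the benzyloxymethyl group on C1 and the alkenyl group on C5 both sit pseudo-equatorial, so the new exocyclic carbon forms trans to the C1 substituent and cis-1,3 to the C5 substituent. Chemoselectivity between the two alkenes is secured by ring size, since the 1,1-disubstituted alkene on C5 could be reached only by 4-exo or 5-endo closure. Slow addition of 10 to excess reductant holds back pinacol coupling and ensures the primary radical is reduced before it can attack the cis-disposed 1,1-disubstituted alkene; any alcohol 9 formed by simple reduction can be re-oxidised and recycled.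

Step 8
Reactants: 11 (1R,2R,3S,4R)-3-[(benzyloxy)methyl]-4-[3-(tert-butyldimethylsilyloxy)prop-1-en-2-yl]-2-methylcyclopentan-1-ol
Product: 12 (1R,2R,3S,4R)-3-[(benzyloxy)methyl]-4-(3-hydroxyprop-1-en-2-yl)-2-methylcyclopentan-1-ol
Conditions: n-Bu4NF, THF, 0 °C → rt
Reagents that add atoms: none
Why: Fluoride cleavage of the silyl ether; the benzyl ether, the secondary alcohol and the alkene are unaffected.

Step 9
Reactants: 12 (1R,2R,3S,4R)-3-[(benzyloxy)methyl]-4-(3-hydroxyprop-1-en-2-yl)-2-methylcyclopentan-1-ol
Product: 14 2-[(1R,2S,3R,4R)-2-[(benzyloxy)methyl]-4-hydroxy-3-methylcyclopentyl]propane-1,3-diol, via alkylborane 13 (not isolated)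
Conditions: 9-BBN (excess), THF, rt → 50 °C; then aq. NaOH, H2O2, 0 °C → rt
Reagents that add atoms: hydrogen peroxide, OO (oxygen of the new hydroxyl); 9-borabicyclo[3.3.1]nonane, B1C2CCCC1CCC2 (boron in intermediate 13 only)
Why: Anti-Markovnikov hydroboration of the 1,1-disubstituted alkene places boron on the terminal carbon, and oxidation replaces it by hydroxyl. The new CH carries two identical hydroxymethyl groups, so it is not a stereocentre in 14 and the epimer mixture in 13 does not matter.

Step 10
Reactants: 14 2-[(1R,2S,3R,4R)-2-[(benzyloxy)methyl]-4-hydroxy-3-methylcyclopentyl]propane-1,3-diol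
Product: 15 (1R,2R,3S,4R)-3-[(benzyloxy)methyl]-4-(2,2-dimethyl-1,3-dioxan-5-yl)-2-methylcyclopentan-1-ol
Conditions: Me2C(OMe)2, PPTS (cat.), acetone, rt
Reagents that add atoms: 2,2-dimethoxypropane, COC(C)(C)OC
Why: Thermodynamic acetonide formation selects the six-membered 1,3-dioxane of the 1,3-diol. The isolated secondary hydroxyl cannot form a cyclic ketal, and any mixed ketal on it is lost on work-up.

Step 11
Reactants: 15 (1R,2R,3S,4R)-3-[(benzyloxy)methyl]-4-(2,2-dimethyl-1,3-dioxan-5-yl)-2-methylcyclopentan-1-ol
Product: 16 (1R,2R,3S,4R)-4-(2,2-dimethyl-1,3-dioxan-5-yl)-3-(hydroxymethyl)-2-methylcyclopentan-1-ol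
Conditions: H2 (1 atm), Pd/C, EtOAc, rt
Reagents that add atoms: none
Why: Hydrogenolysis of the benzyl ether; no alkene remains and the acetonide is stable in a neutral solvent. This leaves exactly the two hydroxyls to be acylated.

Step 12
Reactants: 17 (E)-but-2-enal
Product: 18 (Z)-2-iodobut-2-enal
Conditions: I2, K2CO3, DMAP (cat.), THF/H2O 1:1, 0 °C → rt
Reagents that add atoms: iodine, II
Why: α-Iodination of an enal by amine conjugate addition, iodination of the enolate and elimination. It gives the more stable Z-iodoenal with iodine cis to methyl, which fixes the later E-enal geometry.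

Step 13
Reactants: 18 (Z)-2-iodobut-2-enal
Product: 19 (Z)-2-iodo-1,1-dimethoxybut-2-ene
Conditions: HC(OMe)3, MeOH, p-TsOH·H2O (cat.), rt
Reagents that add atoms: trimethyl orthoformate, COC(OC)OC; methanol, CO
Why: Acid-catalysed acetalisation with the orthoformate as water scavenger; the alkenyl iodide and its geometry are unaffected.

Step 14
Reactants: 19 (Z)-2-iodo-1,1-dimethoxybut-2-ene; 20 acrolein
Product: 21 (2E,4E)-4-(dimethoxymethyl)hexa-2,4-dienal
Conditions: 20 (excess), Pd(OAc)2 (5 mol%), n-Bu4NCl, NaHCO3, DMF, rt → 40 °C
Reagents that add atoms: none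
Why: Heck reaction under ligand-free phase-transfer conditions: zerovalent palladium inserts into the C–I bond with retention, the alkenylpalladium adds to the acrolein terminus and β-hydride elimination gives the E-enal. The weak base leaves the acetal intact.

Step 15
Reactants: 21 (2E,4E)-4-(dimethoxymethyl)hexa-2,4-dienal; 22 dimethyl malonate
Product: 24 dimethyl 2-[(3S,4E)-1,1-dimethoxy-4-(dimethoxymethyl)hex-4-en-3-yl]propanedioate, via Michael adduct aldehyde 23 (not isolated)
Conditions: 22, (R)-2-{bis[3,5-bis(trifluoromethyl)phenyl](trimethylsilyloxy)methyl}pyrrolidine (10 mol%), MeOH, 0 °C → rt; then HC(OMe)3, p-TsOH·H2O (20 mol%), rt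
Reagents that add atoms: trimethyl orthoformate, COC(OC)OC; methanol, CO
Why: Iminium-ion catalysed Michael addition: the catalyst forms an E-iminium ion with one face shielded by the diaryl(silyloxy)methyl group, and malonate adds 1,4 to the open face, which for the R catalyst should set C3′ as S. 1,6-Addition is disfavoured because the δ-carbon is substituted and the γ-carbon fully substituted; the aldehyde is acetalised in the same flask.

Step 16
Reactants: 24 dimethyl 2-[(3S,4E)-1,1-dimethoxy-4-(dimethoxymethyl)hex-4-en-3-yl]propanedioate
Product: 25 methyl (3S,4E)-4-(dimethoxymethyl)-3-(2,2-dimethoxyethyl)hex-4-enoate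
Conditions: LiCl, H2O (2 equiv), DMSO, 140 °C
Reagents that add atoms: none
Why: Krapcho dealkoxycarbonylation: chloride demethylates one ester, the carboxylate loses CO2 and water protonates the ester enolate. The neutral medium spares both acetals, the alkene geometry and the β-stereocentre.

Step 17
Reactants: 25 methyl (3S,4E)-4-(dimethoxymethyl)-3-(2,2-dimethoxyethyl)hex-4-enoate
Product: 26 (3S,4E)-4-(dimethoxymethyl)-3-(2,2-dimethoxyethyl)hex-4-enoic acid
Conditions: LiOH, THF/MeOH/H2O, rt; aq. citric acid to pH 4–5, 0 °C
Reagents that add atoms: lithium hydroxide, [Li+].[OH-] (oxygen of the carboxyl OH)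
Why: Ester saponification; C3′ is not adjacent to the carbonyl and cannot epimerise. Acidification only to pH 4–5 keeps the acetals, and the acid is used at once.

Step 18
Reactants: 16 (1R,2R,3S,4R)-4-(2,2-dimethyl-1,3-dioxan-5-yl)-3-(hydroxymethyl)-2-methylcyclopentan-1-ol; 26 (3S,4E)-4-(dimethoxymethyl)-3-(2,2-dimethoxyethyl)hex-4-enoic acid
Product: 27 (1R,2R,3S,4R)-3-({[(3S,4E)-4-(dimethoxymethyl)-3-(2,2-dimethoxyethyl)hex-4-enoyl]oxy}methyl)-4-(2,2-dimethyl-1,3-dioxan-5-yl)-2-methylcyclopentyl (3S,4E)-4-(dimethoxymethyl)-3-(2,2-dimethoxyethyl)hex-4-enoate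
Conditions: 26 (2.6 equiv), EDC·HCl, DMAP, CH2Cl2, 0 °C → rt
Reagents that add atoms: none
Why: Steglich esterification of the primary and the secondary hydroxyl with excess acid. The acid's stereocentre is β to the carboxyl, so activation cannot epimerise it; acetals and acetonide are inert.

Step 19
Reactants: 27 the bis-ester of step 18
Product: 28 (1R,2R,3S,4R)-4-(1,3-dihydroxypropan-2-yl)-3-({[(3S,4E)-4-formyl-3-(2-oxoethyl)hex-4-enoyl]oxy}methyl)-2-methylcyclopentyl (3S,4E)-4-formyl-3-(2-oxoethyl)hex-4-enoate
Conditions: AcOH/THF/H2O 3:1:1, rt → 40 °C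
Reagents that add atoms: water, O
Why: Acid-catalysed hydrolysis of the four dimethyl acetals and the acetonide in a water-rich medium. The esters and E-enals survive, no base touches the free dialdehyde arms, and excess water keeps the liberated diol from re-forming acetals with the aldehydes.

## Compound list

1 | tert-butyldimethyl(prop-2-yn-1-yloxy)silane | C#CCO[Si](C)(C)C(C)(C)C | starting material
2 | 2-[3-(tert-butyldimethylsilyloxy)prop-1-en-2-yl]-4,4,5,5-tetramethyl-1,3,2-dioxaborolane | C=C(CO[Si](C)(C)C(C)(C)C)B1OC(C)(C)C(C)(C)O1 | intermediate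
3 | 5,6-dihydro-2H-pyran-2-one | O=C1C=CCCO1 | starting material
4 | (R)-4-[3-(tert-butyldimethylsilyloxy)prop-1-en-2-yl]tetrahydro-2H-pyran-2-one | O=C1C[C@H](C(=C)CO[Si](C)(C)C(C)(C)C)CCO1 | intermediate
5 | benzyl chloromethyl ether | ClCOCc1ccccc1 | starting material
6 | (3R,4R)-3-[(benzyloxy)methyl]-4-[3-(tert-butyldimethylsilyloxy)prop-1-en-2-yl]tetrahydro-2H-pyran-2-one | O=C1OCC[C@@H](C(=C)CO[Si](C)(C)C(C)(C)C)[C@@H]1COCc1ccccc1 | intermediate
7 | (3R,4R)-3-[(benzyloxy)methyl]-4-[3-(tert-butyldimethylsilyloxy)prop-1-en-2-yl]tetrahydro-2H-pyran-2-ol (anomer mixture) | OC1OCC[C@@H](C(=C)CO[Si](C)(C)C(C)(C)C)[C@@H]1COCc1ccccc1 | intermediate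
8 | methyltriphenylphosphonium bromide | C[P+](c1ccccc1)(c1ccccc1)c1ccccc1.[Br-] | starting material
9 | (3R,4R)-4-[(benzyloxy)methyl]-3-[3-(tert-butyldimethylsilyloxy)prop-1-en-2-yl]hex-5-en-1-ol | OCC[C@@H](C(=C)CO[Si](C)(C)C(C)(C)C)[C@H](COCc1ccccc1)C=C | intermediate
10 | (3R,4R)-4-[(benzyloxy)methyl]-3-[3-(tert-butyldimethylsilyloxy)prop-1-en-2-yl]hex-5-enal | O=CC[C@@H](C(=C)CO[Si](C)(C)C(C)(C)C)[C@H](COCc1ccccc1)C=C | intermediate
11 | (1R,2R,3S,4R)-3-[(benzyloxy)methyl]-4-[3-(tert-butyldimethylsilyloxy)prop-1-en-2-yl]-2-methylcyclopentan-1-ol | O(Cc1ccccc1)C[C@@H]1[C@@H](C)[C@H](O)C[C@H]1C(=C)CO[Si](C)(C)C(C)(C)C | intermediate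
12 | (1R,2R,3S,4R)-3-[(benzyloxy)methyl]-4-(3-hydroxyprop-1-en-2-yl)-2-methylcyclopentan-1-ol | O(Cc1ccccc1)C[C@@H]1[C@@H](C)[C@H](O)C[C@H]1C(=C)CO | intermediate
13 | B-alkyl-9-borabicyclo[3.3.1]nonane from 12, boron on the former alkene terminus (epimers at the new CH; hydroxyls partly borinated by excess reagent) | O(Cc1ccccc1)C[C@@H]1[C@@H](C)[C@H](O)C[C@H]1C(CO)CB2C3CCCC2CCC3 | intermediate (not isolated)
14 | 2-[(1R,2S,3R,4R)-2-[(benzyloxy)methyl]-4-hydroxy-3-methylcyclopentyl]propane-1,3-diol | O(Cc1ccccc1)C[C@@H]1[C@@H](C)[C@H](O)C[C@H]1C(CO)CO | intermediate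
15 | (1R,2R,3S,4R)-3-[(benzyloxy)methyl]-4-(2,2-dimethyl-1,3-dioxan-5-yl)-2-methylcyclopentan-1-ol | O(Cc1ccccc1)C[C@@H]1[C@@H](C)[C@H](O)C[C@H]1C2COC(C)(C)OC2 | intermediate
16 | (1R,2R,3S,4R)-4-(2,2-dimethyl-1,3-dioxan-5-yl)-3-(hydroxymethyl)-2-methylcyclopentan-1-ol | OC[C@@H]1[C@@H](C)[C@H](O)C[C@H]1C2COC(C)(C)OC2 | intermediate
17 | (E)-but-2-enal (crotonaldehyde) | C/C=C/C=O | starting material
18 | (Z)-2-iodobut-2-enal | C/C=C(\I)C=O | intermediate
19 | (Z)-2-iodo-1,1-dimethoxybut-2-ene | C/C=C(\I)C(OC)OC | intermediate
20 | acrolein (prop-2-enal) | C=CC=O | starting material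
21 | (2E,4E)-4-(dimethoxymethyl)hexa-2,4-dienal | C/C=C(\C=C\C=O)C(OC)OC | intermediate
22 | dimethyl malonate | COC(=O)CC(=O)OC | starting material
23 | dimethyl 2-[(3S,4E)-4-(dimethoxymethyl)-1-oxohex-4-en-3-yl]propanedioate | COC(=O)C(C(=O)OC)[C@H](CC=O)/C(C(OC)OC)=C\C | intermediate (not isolated)
24 | dimethyl 2-[(3S,4E)-1,1-dimethoxy-4-(dimethoxymethyl)hex-4-en-3-yl]propanedioate | COC(=O)C(C(=O)OC)[C@H](CC(OC)OC)/C(C(OC)OC)=C\C | intermediate
25 | methyl (3S,4E)-4-(dimethoxymethyl)-3-(2,2-dimethoxyethyl)hex-4-enoate | COC(=O)C[C@H](CC(OC)OC)/C(C(OC)OC)=C\C | intermediate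
26 | (3S,4E)-4-(dimethoxymethyl)-3-(2,2-dimethoxyethyl)hex-4-enoic acid | OC(=O)C[C@H](CC(OC)OC)/C(C(OC)OC)=C\C | intermediate
27 | (1R,2R,3S,4R)-3-({[(3S,4E)-4-(dimethoxymethyl)-3-(2,2-dimethoxyethyl)hex-4-enoyl]oxy}methyl)-4-(2,2-dimethyl-1,3-dioxan-5-yl)-2-methylcyclopentyl (3S,4E)-4-(dimethoxymethyl)-3-(2,2-dimethoxyethyl)hex-4-enoate | C/C=C(/C(OC)OC)[C@@H](CC(OC)OC)CC(=O)OC[C@@H]1[C@@H](C)[C@H](OC(=O)C[C@H](CC(OC)OC)/C(C(OC)OC)=C\C)C[C@H]1C2COC(C)(C)OC2 | intermediate
28 | (1R,2R,3S,4R)-4-(1,3-dihydroxypropan-2-yl)-3-({[(3S,4E)-4-formyl-3-(2-oxoethyl)hex-4-enoyl]oxy}methyl)-2-methylcyclopentyl (3S,4E)-4-formyl-3-(2-oxoethyl)hex-4-enoate | C/C=C(/C=O)[C@@H](CC=O)CC(=O)OC[C@@H]1[C@@H](C)[C@H](OC(=O)C[C@H](CC=O)/C(C=O)=C\C)C[C@H]1C(CO)CO | target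

## Step count and risks

Total step count: 19. Longest linear sequence: 13 steps (steps 1–11, 18 and 19); the side-chain branch (steps 12–17) joins at step 18.

**Step 7 (key step).** The ketyl adds only slowly to an unactivated alkene, so bimolecular pinacol coupling or simple reduction of the aldehyde may outrun ring closure, and facial control at the carbinol carbon may be incomplete. Fallback: activate the acceptor. Setting out from 9, cross-metathesis with phenyl vinyl sulfone (second-generation Grubbs catalyst, CH2Cl2, 40 °C) would give the (E)-vinyl sulfone alcohol F1. Dess–Martin oxidation would give the vinyl sulfone aldehyde F2. SmI2 in THF/MeOH at −78 °C, without HMPA, should close the ring quickly onto the electron-poor alkene with the same trans preference and give the sulfonylmethyl cyclopentanol F3. Reductive desulfonylation (Na(Hg), Na2HPO4, MeOH) turns the sulfonylmethyl group into the methyl group and returns to the route at 11.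

**Step 2.** The α-branched alkenylboronate may protodeboronate faster than it transmetalates, giving low conversion, and the hindered nucleophile may erode enantioselectivity. Fallback: use a simpler nucleophile and add the oxygen later. Setting out from 3, the same [RhCl(C2H4)2]2/(R)-BINAP addition with commercial isopropenylboronic acid pinacol ester would give the isopropenyl lactone F4. Allylic oxidation (SeO2 cat., t-BuOOH, CH2Cl2) would give the allylic alcohol lactone F5, which is silylated at once (t-BuMe2SiCl, imidazole, DMF) to return at 4.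

**Step 5.** The open form of the lactol is an α-branched β-benzyloxy aldehyde; under the basic ylide, epimerisation at the α-centre or β-elimination of benzyloxide may compete with olefination. Fallback: a two-step Peterson olefination with a non-basic nucleophile. Setting out from 7, Me3SiCH2MgCl/CeCl3 (THF, −78 → 0 °C) would add to the aldehyde form and give the β-hydroxysilane diol F6; elimination with KH in THF returns to the route at 9.

**Step 15.** The γ-branched dienal may form its iminium ion slowly, leading to low conversion or eroded enantioselectivity, and some 1,6-addition cannot be excluded. Fallback: form the C3′–C4′ bond instead, by the reaction used in step 2. Setting out from 19, Miyaura borylation (B2pin2, PdCl2(dppf), KOPh, toluene, 50 °C) would give the alkenylboronate F7. Addition to 3 with [RhCl(C2H4)2]2/(S)-BINAP would give the lactone F8. Methanolysis (K2CO3, MeOH) would give the hydroxy ester F9, Dess–Martin oxidation the aldehyde ester F10, and acetalisation (HC(OMe)3, MeOH, PPTS) rejoins the route at 25.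

**Step 19.** All five acid-labile groups are released at once, so the liberated diol may trap oxocarbenium ions from the acetals, or the free dialdehyde arms may cyclise or isomerise before the slowest acetal is hydrolysed. Fallback: separate the two unmasking events by capping the diol with a fluoride-labile group. Setting out from 14, t-Bu2Si(OTf)2/2,6-lutidine would give the silylene alcohol F11; hydrogenolysis (H2, Pd/C) the silylene diol F12; esterification with 26 as in step 18 the silylene bis-ester F13; transacetalisation (Amberlyst-15, acetone/H2O, rt), with no free diol present, the silylene tetra-aldehyde F14; and buffered HF·pyridine (THF/pyridine, 0 °C) removes the silylene and returns at 28.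

## Further compounds

F1 | step 7 | 4-[(benzyloxy)methyl]-3-[3-(tert-butyldimethylsilyloxy)prop-1-en-2-yl]-6-(phenylsulfonyl)hex-5-en-1-ol, 5E, both stereocentres arranged as in 9 | OCC[C@@H](C(=C)CO[Si](C)(C)C(C)(C)C)[C@H](COCc1ccccc1)/C=C/S(=O)(=O)c1ccccc1
F2 | step 7 | 4-[(benzyloxy)methyl]-3-[3-(tert-butyldimethylsilyloxy)prop-1-en-2-yl]-6-(phenylsulfonyl)hex-5-enal, 5E, both stereocentres arranged as in 10 | O=CC[C@@H](C(=C)CO[Si](C)(C)C(C)(C)C)[C@H](COCc1ccccc1)/C=C/S(=O)(=O)c1ccccc1
F3 | step 7 | 3-[(benzyloxy)methyl]-4-[3-(tert-butyldimethylsilyloxy)prop-1-en-2-yl]-2-[(phenylsulfonyl)methyl]cyclopentan-1-ol, all-trans as in 11 | O(Cc1ccccc1)C[C@@H]1[C@@H](CS(=O)(=O)c2ccccc2)[C@H](O)C[C@H]1C(=C)CO[Si](C)(C)C(C)(C)C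
F4 | step 2 | (R)-4-(prop-1-en-2-yl)tetrahydro-2H-pyran-2-one | O=C1C[C@H](C(C)=C)CCO1
F5 | step 2 | (R)-4-(3-hydroxyprop-1-en-2-yl)tetrahydro-2H-pyran-2-one | O=C1C[C@H](C(=C)CO)CCO1
F6 | step 5 | 4-[(benzyloxy)methyl]-3-[3-(tert-butyldimethylsilyloxy)prop-1-en-2-yl]-6-(trimethylsilyl)hexane-1,5-diol, C5 epimers, other centres as in 9 | OCC[C@@H](C(=C)CO[Si](C)(C)C(C)(C)C)[C@H](COCc1ccccc1)C(O)C[Si](C)(C)C
F7 | step 15 | 2-[(E)-1,1-dimethoxybut-2-en-2-yl]-4,4,5,5-tetramethyl-1,3,2-dioxaborolane | C/C=C(\B1OC(C)(C)C(C)(C)O1)C(OC)OC
F8 | step 15 | (S)-4-[(E)-1,1-dimethoxybut-2-en-2-yl]tetrahydro-2H-pyran-2-one | O=C1C[C@@H](/C(C(OC)OC)=C\C)CCO1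
F9 | step 15 | methyl (3S,4E)-4-(dimethoxymethyl)-3-(2-hydroxyethyl)hex-4-enoate | COC(=O)C[C@H](CCO)/C(C(OC)OC)=C\C
F10 | step 15 | methyl (3S,4E)-4-(dimethoxymethyl)-3-(2-oxoethyl)hex-4-enoate | COC(=O)C[C@H](CC=O)/C(C(OC)OC)=C\C
F11 | step 19 | (1R,2R,3S,4R)-3-[(benzyloxy)methyl]-4-(2,2-di-tert-butyl-1,3,2-dioxasilinan-5-yl)-2-methylcyclopentan-1-ol | O(Cc1ccccc1)C[C@@H]1[C@@H](C)[C@H](O)C[C@H]1C2CO[Si](C(C)(C)C)(C(C)(C)C)OC2
F12 | step 19 | (1R,2R,3S,4R)-4-(2,2-di-tert-butyl-1,3,2-dioxasilinan-5-yl)-3-(hydroxymethyl)-2-methylcyclopentan-1-ol | OC[C@@H]1[C@@H](C)[C@H](O)C[C@H]1C2CO[Si](C(C)(C)C)(C(C)(C)C)OC2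
F13 | step 19 | bis-ester of F12 with two molecules of 26 (acetals intact, diol as di-tert-butylsilylene) | C/C=C(/C(OC)OC)[C@@H](CC(OC)OC)CC(=O)OC[C@@H]1[C@@H](C)[C@H](OC(=O)C[C@H](CC(OC)OC)/C(C(OC)OC)=C\C)C[C@H]1C2CO[Si](C(C)(C)C)(C(C)(C)C)OC2
F14 | step 19 | di-tert-butylsilylene derivative of 28 (all four aldehydes free) | C/C=C(/C=O)[C@@H](CC=O)CC(=O)OC[C@@H]1[C@@H](C)[C@H](OC(=O)C[C@H](CC=O)/C(C=O)=C\C)C[C@H]1C2CO[Si](C(C)(C)C)(C(C)(C)C)OC2
A1 | alternative 1 | bis-Michael adduct with free CH2CHO arms, C4′ dimethyl acetals and an allyl ester on each C2′ | C/C=C(/C(OC)OC)[C@@H](CC=O)C(C(=O)OCC=C)C(=O)OC[C@@H]1[C@@H](C)[C@H](OC(=O)C(C(=O)OCC=C)[C@H](CC=O)/C(C(OC)OC)=C\C)C[C@H]1C2COC(C)(C)OC2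
A2 | alternative 1 | bis(allyl malonate) of diol 16 | C=CCOC(=O)CC(=O)OC[C@@H]1[C@@H](C)[C@H](OC(=O)CC(=O)OCC=C)C[C@H]1C2COC(C)(C)OC2
A3 | alternative 2 | all-trans 4-(tert-butyldimethylsilyloxy)-2-(hydroxymethyl)-3-methylcyclopentan-1-one | OC[C@@H]1[C@@H](C)[C@H](O[Si](C)(C)C(C)(C)C)CC1=O
A4 | alternative 2 | (R)-4-(tert-butyldimethylsilyloxy)cyclopent-2-en-1-one | O=C1C=C[C@H](O[Si](C)(C)C(C)(C)C)C1
A5 | alternative 2 | lithium dimethylcuprate, Me2CuLi | [Li+].C[Cu-]C
A6 | alternative 2 | formaldehyde | C=O
A7 | alternative 3 | ethyl trans-4-acetyl-5-methylcyclopent-1-ene-1-carboxylate | CCOC(=O)C1=CC[C@@H](C(C)=O)[C@@H]1C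
A8 | alternative 3 | ethyl buta-2,3-dienoate | C=C=CC(=O)OCC
A9 | alternative 3 | (E)-pent-3-en-2-one | C/C=C/C(C)=O
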